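Remark on the chemistry: formaldehyde (2) is assumed to be used as paraformaldehyde. Both halves are numbered as chromans (O1, C2, C3, C4, C4a, C5 to C8, C8a); rings A and C are the benzene and dihydropyran of the dihydroxylated half, rings B and D those of the half that carries the chain.

## Analysis of the target

The target (16, C25H30O5) is a dihydrochalcone-type ketone in which a propan-1-one chain joins two 2,2-dimethylchromans. The carbonyl carbon sits on C6 of a 5,7-dihydroxy-2,2-dimethylchroman (rings A and C), and the far CH2 sits on C6 of an otherwise unsubstituted 2,2-dimethylchroman (rings B and D). There is no stereocentre, because each C2 carries two methyl groups, so the whole problem is one of constitution and regiochemistry. The sensitive parts are the chelated 2,6-dihydroxyaryl ketone, the oxidisable and easily over-alkylated phloroglucinol-type ring A, and the two tertiary alkyl aryl ethers. Of these ethers, the one in ring C has O1 para to the ketone and can ionise at O1–C2 under strong acid. The first difficulty is ring A: C6 and C8 are both flanked by two oxygen atoms and activated by all three, yet the ketone must stand at C6 only. The second is ring D, which has to be annulated across the phenol oxygen and one ortho carbon of ring B with the quaternary carbon on oxygen, while the chain para to that oxygen stays untouched. The strategy rests on ring D read as O1–C2–C3–C4: C2 with its methyls and C3 are the two alkene carbons of isobutylene (5), and C4 is a benzylic CH2 ortho to the phenol oxygen. Ring D is therefore the cycloadduct of an ortho-quinone methide of ring B with 5.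

## Retrosynthetic reasoning

**16 to 15.** The two phenols of ring A are masked as methoxymethyl ethers in 15, and the two acetal O–CH2 bonds are cut last. These groups are carried because they are the directing groups that fix the site of fragment union one step earlier. Their removal needs only dilute acid, which the chelated ketone and both chroman ethers should tolerate.

**15 to 13 and 8.** The bond between C6 of ring A and the carbonyl carbon is cut. This splits the molecule into two chroman halves of similar size and makes the route convergent. The polarity chosen is an aryl anion at C6 (14, from 13) and an acyl cation equivalent (amide 8). An electrophilic acylation of the free diol 12 was not chosen, because nothing in 12 would decide between C6 and C8. In 13, C6–H is the only hydrogen lying between two chelating acetal ethers, so directed metalation should place the metal there. The forward step therefore has to deprotonate selectively and add the carbanion once to the amide.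

**13 to 12 to 9 and 10.** Ring C is opened at O1–C2 and at C4–C4a, which leads back to the symmetrical triol 9 and the C5 allylic alcohol 10 by way of the C-prenylated triol 11. All three ring positions of 9 are equivalent, so no regiochemical question arises in making 12. The only demand is to stop after one annulation.

**8 to 7.** This is a change of the acyl function only. The N-methoxy-N-methyl amide is chosen over the ester because its tetrahedral adduct with 14 is held by chelation and cannot take up a second aryl group.

**7 to 4 and 5 (key disconnection).** Ring D is cut at C3–C4 and at O1–C2. This reveals 5 and the ortho-quinone methide 6, which is drawn from the 2-hydroxybenzyl alcohol 4 by dehydration. Cutting here uses the chain-bearing aromatic ring as it is bought and brings in C2, C3 and both methyl groups in one piece. No prenyl group has to be installed and no separate cyclisation is needed. The forward reaction must generate 6 in the presence of a large excess of 5 and close the ring with the quaternary carbon on oxygen.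

**4 to 3 to 1 and 2.** The benzylic carbon C4 is removed from the ring of 1, which leaves the commercial phenol 1 and formaldehyde 2. A boron template ties the phenol oxygen and the new CH2–O together as the cyclic boronate 3. This restricts the reaction to one ortho position and keeps the hydroxymethyl group from condensing further. The para position is already occupied by the chain, so only ortho attack is possible.

## Alternatives that were turned down

**Alternative 1:** Ring D would be made by ring expansion, the disconnection being the C4–C4a bond with ring B traced back to a cyclohexadienone.
- Forward key step: 4-(3-hydroxy-3-methylbutyl)phenol A3 is dearomatised by a hypervalent-iodine oxidant to the spiro ether 2,2-dimethyl-1-oxaspiro[4.5]deca-6,9-dien-8-one A2. Acid then triggers a dienone–phenol rearrangement in which the ring CH2 shifts from the spiro carbon to the neighbouring dienone carbon, giving 2,2-dimethylchroman-6-ol A1.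
- For it: the quaternary carbon is bonded to oxygen before the rearrangement, so the 2,2-dimethyl orientation is certain. Carbon migration is favoured because the oxygen left behind stabilises the cation. No pressurised gas or high temperature is needed.
- Against it: A1 carries a hydroxyl at C6, exactly where 16 has the carbon chain. The para oxygen that makes the dearomatisation possible must be removed again, through a sulfonate, a cross-coupling with a three-carbon partner and adjustment to the propanoyl level. That is three or four further steps, one of them with a precious metal. The spiro ether can also revert by C–O ionisation under the acid.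
- Comparison: on certainty of ring formation this route is probably stronger than a high-temperature cycloaddition. The chosen strategy instead has the chain in place from 1, makes no redox detour, and reaches 7 in three steps.

**Alternative 2:** The bond from ring A to the carbonyl carbon would be formed together with a lactone that is later destroyed.
- Forward key step: 9 is condensed with 2-[(2,2-dimethylchroman-6-yl)methyl]propanedioic acid A5 under strongly dehydrating Lewis-acid conditions. This forms the aryl–carbon bond and a lactone C–O bond and gives the 4-hydroxycoumarin A4. Lactone hydrolysis and decarboxylation would then release the ketone 3-(2,2-dimethylchroman-6-yl)-1-(2,4,6-trihydroxyphenyl)propan-1-one A6.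
- For it: acylation of the symmetrical 9 is regiochemically beyond question. On this point it is stronger than the chelation-controlled metalation of 13 in the chosen route.
- Against it: a ring is built only to be opened, and one carbon is lost as carbon dioxide. A5 already contains ring D, so the ring D problem is not addressed at all. The dehydrating acid conditions threaten the tertiary ether of A5. A6 still lacks ring C, and annulating it on a 2,4,6-trihydroxyaryl ketone reopens the choice between the hydroxyl para and the hydroxyl ortho to the ketone, that is, between the 6-acyl and the 8-acyl chroman.
- Comparison: it is longer and only postpones the regiochemical problem of ring A. The chosen route has ring C in place before the halves are joined and decides C6 against C8 through the placement of two directing groups.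

**Alternative 3:** Ring B itself would be built, with ring D closing in the same step; the disconnections are the C4a–C8a and C5–C6 bonds.
- Forward key step: the pyridazine A8 carries a terminal alkyne on an O–C(CH3)2–CH2–CH2 tether at C3 and the ring A ketone chain at C6. On heating it undergoes an intramolecular inverse-electron-demand Diels–Alder reaction across C3 and C6 and loses its two nitrogen atoms as gas. The product is the bis(methoxymethyl) ether A7, which has the constitution of 15.
- For it: one step closes two rings, the tether dictates the regiochemistry absolutely, gas loss makes the step irreversible, and the product is one deprotection from 16. On regiocontrol of ring D it is stronger than any intermolecular cycloaddition.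
- Against it: a pyridazine with an alkoxy donor and an alkyl group and no electron-withdrawing substituent is a reluctant azadiene, so very high temperatures are to be expected. At those temperatures the tertiary alkyl heteroaryl ether of A8 can eliminate. Making that hindered ether by substitution on the heterocycle is itself difficult. A8 also needs a long linear synthesis that already contains the complete ring A half.
- Comparison: ring B can be bought as part of 1, so building it anew gains nothing for this target. The chosen strategy offers commodity starting materials and a much shorter sequence, and accepts a pressurised gas in exchange.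

Key step: step 3

## Route

Step 1
Reactants: 1 methyl 3-(4-hydroxyphenyl)propanoate; 2 formaldehyde (as paraformaldehyde)
Product: 3 methyl 3-(2-phenyl-4H-1,3,2-benzodioxaborinin-6-yl)propanoate
Conditions: PhB(OH)2 (1.1 equiv), (CH2O)n, EtCO2H (cat.), PhMe, reflux, Dean–Stark
Reagents that add atoms: phenylboronic acid, OB(O)c1ccccc1
Why: Boron-templated ortho-hydroxymethylation of a phenol: the aryloxyboron species delivers formaldehyde to the ortho carbon through a six-membered transition state, and the new benzylic alcohol is trapped at once as the cyclic boronate, which stops diarylmethane formation and a second hydroxymethylation. The para position is blocked by the propanoate chain, so only one constitution can form.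

Step 2
Reactants: 3 methyl 3-(2-phenyl-4H-1,3,2-benzodioxaborinin-6-yl)propanoate
Product: 4 methyl 3-[4-hydroxy-3-(hydroxymethyl)phenyl]propanoate
Conditions: 30% aq H2O2, THF, 0 °C to rt
Reagents that add atoms: none
Why: Oxidative cleavage of the boron–phenyl bond (1,2-shift of phenyl from boron to oxygen) turns the boronate into a borate that hydrolyses under near-neutral conditions, so the acid-sensitive 2-hydroxybenzyl alcohol is released without exposure to acid. The methyl ester is not touched at this temperature.

Step 3
Reactants: 4 methyl 3-[4-hydroxy-3-(hydroxymethyl)phenyl]propanoate; 5 2-methylpropene (isobutylene)
Product: 7 methyl 3-(2,2-dimethylchroman-6-yl)propanoate, via ortho-quinone methide 6 (not isolated)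
Conditions: 5 (ca. 20 equiv, condensed in at −78 °C), PhMe (0.05 M in 4), sealed steel autoclave, 180–200 °C
Reagents that add atoms: none
Why: At about 180–200 °C the 2-hydroxybenzyl alcohol loses water through a hydrogen-bonded six-centre transition state and gives the ortho-quinone methide 6, a 1-oxabutadiene whose cycloaddition restores the aromatic sextet of ring B. The closest known reaction type is the thermal inverse-electron-demand hetero-Diels–Alder trapping of ortho-quinone methides from 2-hydroxybenzyl alcohols by alkenes, which with 1,1-disubstituted alkenes gives 2,2-disubstituted chromans. Ring D is closed by an intermolecular [4+2] cycloaddition in which four ring atoms (O1, C8a, C4a, C4) come from 6 and two (C2, C3) from 5; the new bonds C3–C4 and O1–C2 form in one asynchronous step with carbon–carbon bonding running ahead. No stereocentre is created, since C2 carries two identical methyl groups and C3 and C4 are methylenes. The step needs the 2,2- and not the 3,3-dimethyl orientation: the exocyclic CH2 of 6 is the electrophilic terminus and the CH2 of 5 the nucleophilic one, so positive charge builds up on the tertiary carbon, which is then captured by the phenoxide-like oxygen. It also needs the cross reaction to outrun self-condensation of 6, which the large excess of 5 under pressure and the low concentration of 4 are meant to secure. Only one quinone methide can arise, because there is a single hydroxymethyl group and the para position carries the chain; the methyl ester takes no part and should tolerate the neutral thermal conditions.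

Step 4
Reactants: 7 methyl 3-(2,2-dimethylchroman-6-yl)propanoate
Product: 8 3-(2,2-dimethylchroman-6-yl)-N-methoxy-N-methylpropanamide
Conditions: MeNHOMe·HCl (1.5 equiv), i-PrMgCl (3 equiv), THF, −20 to 0 °C
Reagents that add atoms: N,O-dimethylhydroxylamine hydrochloride, CNOC.Cl
Why: Direct aminolysis of a methyl ester by the magnesium amide formed in the flask (Weinreb amide formation). The chroman ether and the aromatic ring are inert to the Grignard base at this temperature.

Step 5
Reactants: 9 phloroglucinol; 10 2-methylbut-3-en-2-ol
Product: 12 2,2-dimethylchroman-5,7-diol, via 2-prenylphloroglucinol 11 (not isolated)
Conditions: 9 (3 equiv), 10 (1 equiv), BF3·OEt2, dioxane, rt to 50 °C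
Reagents that add atoms: none
Why: Friedel–Crafts C-prenylation of the triol by the allyl cation from the tertiary allylic alcohol, followed by acid-catalysed Markovnikov addition of the neighbouring hydroxyl to the trisubstituted alkene, which closes the six-membered ether through the tertiary cation. All ring positions of 9 are equivalent, and the excess of 9 holds back a second annulation.

Step 6
Reactants: 12 2,2-dimethylchroman-5,7-diol
Product: 13 5,7-bis(methoxymethoxy)-2,2-dimethylchroman
Conditions: NaH (2.5 equiv), MOMCl (2.4 equiv), DMF, 0 °C to rt
Reagents that add atoms: chloromethyl methyl ether, COCCl
Why: Williamson-type O-alkylation of both phenoxides by a hard electrophile. The acetal ethers are chosen because they direct the metalation of the next step and leave under mild acid.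

Step 7
Reactants: 13 5,7-bis(methoxymethoxy)-2,2-dimethylchroman; 8 3-(2,2-dimethylchroman-6-yl)-N-methoxy-N-methylpropanamide
Product: 15 1-[5,7-bis(methoxymethoxy)-2,2-dimethylchroman-6-yl]-3-(2,2-dimethylchroman-6-yl)propan-1-one, via aryllithium 14 (not isolated)
Conditions: 13 (1.2 equiv), n-BuLi (1.15 equiv), THF, 0 °C to rt; then 8 (1.0 equiv), −78 to 0 °C; aq NH4Cl
Reagents that add atoms: none
Why: Directed ortho-metalation followed by Weinreb ketone synthesis: C6–H is the only hydrogen flanked by two chelating methoxymethyl ethers, and the C5 ether is turned towards C6 by the ring substituent at C4a, so lithiation should prefer C6 over C8, which has one such ether and the ring oxygen. The aryllithium adds once to the amide because the N-methoxy chelate holds the tetrahedral adduct until work-up.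

Step 8
Reactants: 15 1-[5,7-bis(methoxymethoxy)-2,2-dimethylchroman-6-yl]-3-(2,2-dimethylchroman-6-yl)propan-1-one
Product: 16 1-(5,7-dihydroxy-2,2-dimethylchroman-6-yl)-3-(2,2-dimethylchroman-6-yl)propan-1-one
Conditions: 3 M aq HCl, MeOH, 50 °C
Reagents that add atoms: none
Why: Acid-catalysed acetal exchange removes both methoxymethyl ethers as dimethoxymethane, and the freed phenols are stabilised by chelation to the ketone. The two tertiary alkyl aryl ethers should survive dilute acid in methanol at this temperature.

## Compound list

1 | methyl 3-(4-hydroxyphenyl)propanoate | COC(=O)CCc1ccc(O)cc1 | starting material
2 | formaldehyde (used as paraformaldehyde) | C=O | starting material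
3 | methyl 3-(2-phenyl-4H-1,3,2-benzodioxaborinin-6-yl)propanoate | COC(=O)CCc1ccc2OB(c3ccccc3)OCc2c1 | intermediate
4 | methyl 3-[4-hydroxy-3-(hydroxymethyl)phenyl]propanoate | COC(=O)CCc1ccc(O)c(CO)c1 | intermediate
5 | 2-methylpropene (isobutylene) | CC(C)=C | starting material
6 | methyl 3-(3-methylidene-4-oxocyclohexa-1,5-dien-1-yl)propanoate (ortho-quinone methide, formed in the flask) | COC(=O)CCC1=CC(=C)C(=O)C=C1 | intermediate
7 | methyl 3-(2,2-dimethylchroman-6-yl)propanoate | COC(=O)CCc1ccc2OC(C)(C)CCc2c1 | intermediate
8 | 3-(2,2-dimethylchroman-6-yl)-N-methoxy-N-methylpropanamide | CON(C)C(=O)CCc1ccc2OC(C)(C)CCc2c1 | intermediate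
9 | phloroglucinol (benzene-1,3,5-triol) | Oc1cc(O)cc(O)c1 | starting material
10 | 2-methylbut-3-en-2-ol | CC(C)(O)C=C | starting material
11 | 2-(3-methylbut-2-en-1-yl)benzene-1,3,5-triol (2-prenylphloroglucinol, formed in the flask) | CC(C)=CCc1c(O)cc(O)cc1O | intermediate
12 | 2,2-dimethylchroman-5,7-diol | CC1(C)CCc2c(O)cc(O)cc2O1 | intermediate
13 | 5,7-bis(methoxymethoxy)-2,2-dimethylchroman | COCOc1cc(OCOC)c2CCC(C)(C)Oc2c1 | intermediate
14 | [5,7-bis(methoxymethoxy)-2,2-dimethylchroman-6-yl]lithium (formed in the flask) | [Li]c1c(OCOC)cc2OC(C)(C)CCc2c1OCOC | intermediate
15 | 1-[5,7-bis(methoxymethoxy)-2,2-dimethylchroman-6-yl]-3-(2,2-dimethylchroman-6-yl)propan-1-one | CC1(C)CCc2cc(CCC(=O)c3c(OCOC)cc4OC(C)(C)CCc4c3OCOC)ccc2O1 | intermediate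
16 | 1-(5,7-dihydroxy-2,2-dimethylchroman-6-yl)-3-(2,2-dimethylchroman-6-yl)propan-1-one | CC1(C)CCc2cc(CCC(=O)c3c(O)cc4c(c3O)CCC(C)(C)O4)ccc2O1 | target

## Step count and least certain steps

Total step count: 8. Longest linear sequence: 6 steps (steps 1, 2, 3, 4, 7 and 8, from 1). The ring A branch (steps 5 and 6) joins at step 7.

**Step 3 (key step).** The most likely failure is that the quinone methide is consumed by self-condensation faster than it adds the alkene. The hydroxyl groups of unreacted 4 can add to it and it can oligomerise. Isobutylene is an unpolarised, only modestly electron-rich dienophile, and the temperature needed for dehydration is high. An ene-type hydrogen transfer in place of ring closure is also conceivable, though its open-chain product would close to the same chroman on exposure to acid. The fallback abandons the quinone methide and sets out from 1. Acid-catalysed reaction of 1 with isoprene (85% H3PO4 in xylene at 30–40 °C, or Amberlyst 15) should alkylate the ring ortho to the phenol by a Friedel–Crafts reaction and give methyl 3-[4-hydroxy-3-(3-methylbut-2-en-1-yl)phenyl]propanoate F1. Under the same acid F1 closes by Markovnikov addition of the phenol to the alkene and comes back to the route at 7. Steps 1 to 3 are then not needed.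

**Step 7.** Two processes may interfere. One is competing metalation at C8, where the ring oxygen and one acetal ether can also hold lithium. The other is proton transfer from the CH2 next to the amide carbonyl to the hindered aryllithium, which returns 13 and an unreactive enolate. The fallback changes the bond formation from anionic to electrophilic and sets out from 7. Saponification (LiOH, THF/H2O) gives 3-(2,2-dimethylchroman-6-yl)propanoic acid F2. Friedel–Crafts acylation of the unprotected diol 12 with F2 in BF3·OEt2 at 70–80 °C then comes back to the route at 16. Steps 4, 6, 7 and 8 fall away. This variant has no organolithium and no protecting groups, but it gives up directed regiocontrol. Acylation at C8 will compete, and the isomer with the ketone between the two hydroxyls has to be separated from it, which is why it is the fallback and not the main route.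

**Step 5.** The risk is over-reaction of the very nucleophilic triol, namely a second or third prenylation and annulation, or O-prenylation, even with 9 in excess. The fallback sets out from 9 and builds ring C at the ketone oxidation level. Acylation and oxa-Michael ring closure with 3-methylbut-2-enoic acid (MeSO3H/P2O5, 70 °C) should give 5,7-dihydroxy-2,2-dimethylchroman-4-one F3. The acyl group deactivates the ring towards a second annulation. Clemmensen reduction of F3 (amalgamated zinc, HCl) removes the carbonyl oxygen and comes back to the route at 12.

**Step 1.** The risk is further condensation at the new benzylic carbon with a second molecule of phenol (diarylmethane formation), or incomplete conversion if water removal is inefficient. The fallback sets out from 1 and introduces the carbon at the aldehyde level. Magnesium-mediated ortho-formylation (MgCl2, Et3N, paraformaldehyde 2, MeCN, reflux) should give methyl 3-(3-formyl-4-hydroxyphenyl)propanoate F4. Reduction of the aldehyde with NaBH4 in MeOH at 0 °C leaves the ester alone and comes back to the route at 4. Steps 1 and 2 are then replaced.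

## Further compounds

F1 | step 3 | methyl 3-[4-hydroxy-3-(3-methylbut-2-en-1-yl)phenyl]propanoate | COC(=O)CCc1ccc(O)c(CC=C(C)C)c1
F2 | step 7 | 3-(2,2-dimethylchroman-6-yl)propanoic acid | OC(=O)CCc1ccc2OC(C)(C)CCc2c1
F3 | step 5 | 5,7-dihydroxy-2,2-dimethylchroman-4-one | CC1(C)CC(=O)c2c(O)cc(O)cc2O1
F4 | step 1 | methyl 3-(3-formyl-4-hydroxyphenyl)propanoate | COC(=O)CCc1ccc(O)c(C=O)c1
A1 | alternative 1 | 2,2-dimethylchroman-6-ol | CC1(C)CCc2cc(O)ccc2O1
A2 | alternative 1 | 2,2-dimethyl-1-oxaspiro[4.5]deca-6,9-dien-8-one | CC1(C)CCC2(O1)C=CC(=O)C=C2
A3 | alternative 1 | 4-(3-hydroxy-3-methylbutyl)phenol | CC(C)(O)CCc1ccc(O)cc1
A4 | alternative 2 | 3-[(2,2-dimethylchroman-6-yl)methyl]-4,5,7-trihydroxy-2H-chromen-2-one | O=C1Oc2cc(O)cc(O)c2C(O)=C1Cc1ccc2OC(C)(C)CCc2c1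
A5 | alternative 2 | 2-[(2,2-dimethylchroman-6-yl)methyl]propanedioic acid | OC(=O)C(Cc1ccc2OC(C)(C)CCc2c1)C(O)=O
A6 | alternative 2 | 3-(2,2-dimethylchroman-6-yl)-1-(2,4,6-trihydroxyphenyl)propan-1-one | CC1(C)CCc2cc(CCC(=O)c3c(O)cc(O)cc3O)ccc2O1
A7 | alternative 3 | 1-[5,7-bis(methoxymethoxy)-2,2-dimethylchroman-6-yl]-3-(2,2-dimethylchroman-6-yl)propan-1-one | CC1(C)CCc2cc(CCC(=O)c3c(OCOC)cc4OC(C)(C)CCc4c3OCOC)ccc2O1
A8 | alternative 3 | 1-[5,7-bis(methoxymethoxy)-2,2-dimethylchroman-6-yl]-3-{6-[(2-methylhex-5-yn-2-yl)oxy]pyridazin-3-yl}propan-1-one | C#CCCC(C)(C)Oc1ccc(CCC(=O)c2c(OCOC)cc3OC(C)(C)CCc3c2OCOC)nn1
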